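**Retrosynthetic overview**

1. The (Z)-ylidene butenolide is formed last, from a terminal enynol and (Z)-3-iodobut-2-enoic acid by tandem Sonogashira coupling and 5-exo-dig lactonisation. The E trisubstituted alkene comes from a Horner–Wadsworth–Emmons reaction on a saturated ester.
2. The C9–C11 bond is cut by Negishi coupling to the ring B enol triflate, which comes from the C9 decalone.
3. Ring A is cut at C1–C10 and C3–C4 in a formal [3+3] annulation of 6-methylcarvone (ring B, chiral pool) with the three-carbon linchpin 2,3-bis(phenylsulfonyl)propene.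
4. Enabling feature: in ring A the quaternary carbons C10 (angular methyl) and C4 (gem-dimethyl) are 1,3-related through C5–H. C10 is α to C9, which is sp2 in the target and can therefore be a ketone, and C4 can be the inner carbon of an isopropenyl group. This C9(=O)–C10–C5–C4 array is the C1(=O)–C6–C5–isopropenyl array of (R)-carvone, and C1–C2–C3 are three CH2 groups, so an allyl unit with a traceless sulfone on C2 fits between them.
5. Ring order: ring B (from carvone), then ring A (key step), then the butenolide ring.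

Key step: step 2

Remark: the bicyclic part is numbered as in drimanes (ring A C1–C5 and C10, ring B C5–C10, side chain from C11), and the target is read as the trans-fused (5S,10S) decalin with a Z ylidene butenolide and an E trisubstituted alkene. C8 and the sulfone-bearing C2 are stereogenic only in intermediates and are carried as mixtures.

**Route**

Step 1
Reactants: 1 (R)-(−)-carvone
Product: 2 (5R)-2,6-dimethyl-5-(prop-1-en-2-yl)cyclohex-2-en-1-one (6-methylcarvone; both C6 epimers)
Conditions: LiN(iPr)2 (1.05 equiv), THF, −78 °C; MeI, −78 to 0 °C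
Reagents that add atoms: iodomethane, CI
Why: Kinetic α′-deprotonation gives the cross-conjugated lithium dienolate, and its C-methylation (enolate alkylation) installs the future angular methyl at C6; the C6 configuration is irrelevant because this carbon is enolised again in step 2.

Step 2
Reactants: 2 6-methylcarvone; 3 2,3-bis(phenylsulfonyl)prop-1-ene
Product: 5 (4aS,8aS)-2,5,5,8a-tetramethyl-7-(phenylsulfonyl)-4a,5,6,7,8,8a-hexahydronaphthalen-1(4H)-one (both epimers at the sulfone carbon), via allylated carvone 4 (not isolated)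
Conditions: LiN(iPr)2 (1.05 equiv), THF, −78 °C; 3, −78 to 0 °C; then EtOH, Fe(acac)3 (50 mol %), PhSiH3 (2.5 equiv), 60 °C, same flask
Reagents that add atoms: 2,3-bis(phenylsulfonyl)prop-1-ene, C=C(CS(=O)(=O)c1ccccc1)S(=O)(=O)c1ccccc1
Why: Kinetic deprotonation of 2 at C6 (the future C10) gives the lithium dienolate, which attacks the CH2 terminus of 3 and expels benzenesulfinate (SN2′-type addition–elimination, the enolate allylation known for 2-sulfonylallyl multi-coupling reagents) to form C1–C10 and leave a vinyl sulfone; in the same flask the iron hydride formed from Fe(acac)3 and PhSiH3 then delivers a hydrogen atom to the CH2 of the electron-rich isopropenyl group, and the tertiary C4 radical adds to the unsubstituted vinyl sulfone carbon (C3) before the α-sulfonyl radical is reduced and protonated (hydrogen-atom-transfer reductive olefin coupling of the Giese type). The two events add up to a formal [3+3] annulation whose ionic counterpart is the α,α′-annulation of ketone derivatives with 2-(halomethyl)acrylates. Ring A closes in the 6-endo-trig radical mode, dictated by the sulfone because the 5-exo path would need attack at the substituted and polarity-mismatched carbon. C10 is set in the intermolecular alkylation by the C5 isopropenyl group, which sits pseudoaxial beside the enolate methyl so that the electrophile enters anti to it; this puts C1 trans to C4 and gives the trans ring fusion with the (5S,10S) pattern of the target, whereas C5 is carried over from carvone, C4 is not stereogenic and the sulfone carbon C2 is an inconsequential mixture. Fixing C10 before ring closure is deliberate, since closing the ring by an enolate attack on C10 would favour the cis-fused isomer. The step needs hydrogen-atom transfer to the 1,1-disubstituted donor alkene in preference to the enone and vinyl sulfone, which the electron-poor character of both acceptors secures, and any partial reduction of the enone is harmless because step 3 saturates it anyway.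

Step 3
Reactants: 5 enone sulfone
Product: 6 (4aS,8aS)-2,5,5,8a-tetramethyloctahydronaphthalen-1(2H)-one (both C2 epimers)
Conditions: Li (6 equiv), NH3(l)/THF, t-BuOH (1 equiv), −78 to −33 °C; isoprene, then NH4Cl
Reagents that add atoms: none
Why: Dissolving-metal reduction reduces the enone to its lithium enolate (protonated on quench, which also shields the ketone from over-reduction) and cleaves the alkyl–sulfonyl bond reductively, so the traceless sulfone and the C7–C8 double bond are removed together while C5 and C10 stay untouched.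

Step 4
Reactants: 6 decalone
Product: 7 (4aS,8aS)-2,5,5,8a-tetramethyl-3,4,4a,5,6,7,8,8a-octahydronaphthalen-1-yl trifluoromethanesulfonate
Conditions: KN(SiMe3)2, THF, −78 to 0 °C; PhNTf2, −78 °C to rt
Reagents that add atoms: N-phenylbis(trifluoromethanesulfonimide), O=S(=O)(N(c1ccccc1)S(=O)(=O)C(F)(F)F)C(F)(F)F
Why: C10 is quaternary, so the ketone can enolise only toward C8, and O-sulfonylation of that potassium enolate (enol triflate formation) gives the tetrasubstituted C8=C9 double bond regiospecifically and erases the C8 stereocentre.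

Step 5
Reactants: 7 enol triflate; 8 4-ethoxy-4-oxobutylzinc bromide
Product: 9 ethyl 4-[(4aS,8aS)-2,5,5,8a-tetramethyl-3,4,4a,5,6,7,8,8a-octahydronaphthalen-1-yl]butanoate
Conditions: Pd(PPh3)4 (5 mol %), LiCl, THF/NMP, 60 °C
Reagents that add atoms: 4-ethoxy-4-oxobutylzinc bromide, CCOC(=O)CCC[Zn]Br
Why: Negishi sp2–sp3 coupling of an alkenyl triflate with a primary alkylzinc halide tolerates the ester and forms C9–C11 without moving the tetrasubstituted double bond.

Step 6
Reactants: 9 ester; 10 3-(trimethylsilyl)prop-2-ynal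
Product: 13 ethyl (2E)-2-{2-[(4aS,8aS)-2,5,5,8a-tetramethyl-3,4,4a,5,6,7,8,8a-octahydronaphthalen-1-yl]ethyl}-5-(trimethylsilyl)pent-2-en-4-ynoate, via ketene acetal phosphate 11 (not isolated), via phosphono ester 12 (not isolated)
Conditions: LiN(iPr)2 (1.05 equiv), THF, −78 °C; ClP(O)(OEt)2, −78 to 0 °C; LiN(iPr)2 (2.2 equiv), −78 to 0 °C; 10, −78 °C to rt
Reagents that add atoms: 3-(trimethylsilyl)prop-2-ynal, C[Si](C)(C)C#CC=O; diethyl chlorophosphate, CCOP(=O)(Cl)OCC (its atoms stay only in 11 and 12)
Why: O-phosphorylation of the ester enolate, base-induced 1,3-phosphoryl migration to the lithiated α-phosphono ester and Horner–Wadsworth–Emmons olefination of the unhindered ynal run in one flask, and the E isomer (ester trans to the alkynyl group, as the target requires) is expected to predominate, with any Z isomer to be removed by chromatography.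

Step 7
Reactants: 13 enynoate
Product: 14 (2E)-2-{2-[(4aS,8aS)-2,5,5,8a-tetramethyl-3,4,4a,5,6,7,8,8a-octahydronaphthalen-1-yl]ethyl}-5-(trimethylsilyl)pent-2-en-4-yn-1-ol
Conditions: iBu2AlH (2.5 equiv), CH2Cl2, −78 to 0 °C; aqueous potassium sodium tartrate
Reagents that add atoms: none
Why: 1,2-Reduction of the conjugated ester by the aluminium hydride gives the primary allylic alcohol without touching the silylalkyne or the alkene geometry.

Step 8
Reactants: 14 silyl enynol
Product: 15 (2E)-2-{2-[(4aS,8aS)-2,5,5,8a-tetramethyl-3,4,4a,5,6,7,8,8a-octahydronaphthalen-1-yl]ethyl}pent-2-en-4-yn-1-ol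
Conditions: K2CO3 (20 mol %), MeOH, rt
Reagents that add atoms: none
Why: Methanolysis of the alkynyl C–Si bond (protodesilylation) frees the terminal alkyne for coupling and leaves the rest of the molecule unchanged.

Step 9
Reactants: 16 but-2-ynoic acid
Product: 17 (2Z)-3-iodobut-2-enoic acid
Conditions: NaI, AcOH, 110 °C
Reagents that add atoms: sodium iodide, [Na+].[I-]
Why: Conjugate hydroiodination of the ynoic acid proceeds by anti addition (iodide at C3, proton at C2) and should therefore give the Z acid with iodine and carboxyl cis, the geometry needed for lactonisation.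

Step 10
Reactants: 15 terminal enynol; 17 (2Z)-3-iodobut-2-enoic acid
Product: 19 (5Z)-5-{(2E)-3-(hydroxymethyl)-5-[(4aS,8aS)-2,5,5,8a-tetramethyl-3,4,4a,5,6,7,8,8a-octahydronaphthalen-1-yl]pent-2-en-1-ylidene}-4-methylfuran-2(5H)-one (target), via enynoic acid 18 (not isolated)
Conditions: PdCl2(PPh3)2 (5 mol %), CuI (10 mol %), Et3N (3 equiv), MeCN, rt, degassed
Reagents that add atoms: (2Z)-3-iodobut-2-enoic acid, C/C(I)=C/C(=O)O
Why: Sonogashira coupling gives the (Z)-enynoic acid, whose carboxylate adds anti across the metal-activated alkyne in the 5-exo-dig mode (tandem coupling–lactonisation of β-iodoacrylic acids), so the ring oxygen and the dienyl chain end up cis (the Z ylidene butenolide) and the free allylic alcohol is tolerated.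

**Compound list**

1 | (R)-(−)-carvone, (5R)-2-methyl-5-(prop-1-en-2-yl)cyclohex-2-en-1-one | CC(=C)[C@@H]1CC=C(C)C(=O)C1 | starting material
2 | (5R)-2,6-dimethyl-5-(prop-1-en-2-yl)cyclohex-2-en-1-one (6-methylcarvone, both C6 epimers) | CC(=C)[C@@H]1CC=C(C)C(=O)C1C | intermediate
3 | 2,3-bis(phenylsulfonyl)prop-1-ene | C=C(CS(=O)(=O)c1ccccc1)S(=O)(=O)c1ccccc1 | starting material
4 | (5S,6S)-2,6-dimethyl-6-[2-(phenylsulfonyl)prop-2-en-1-yl]-5-(prop-1-en-2-yl)cyclohex-2-en-1-one (allyl unit trans to isopropenyl) | O=C1C(C)=CC[C@@H](C(C)=C)[C@]1(C)CC(=C)S(=O)(=O)c1ccccc1 | intermediate (not isolated)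
5 | (4aS,8aS)-2,5,5,8a-tetramethyl-7-(phenylsulfonyl)-4a,5,6,7,8,8a-hexahydronaphthalen-1(4H)-one (C7 epimers) | O=C1C(C)=CC[C@H]2C(C)(C)CC(S(=O)(=O)c3ccccc3)C[C@]12C | intermediate
6 | (4aS,8aS)-2,5,5,8a-tetramethyloctahydronaphthalen-1(2H)-one (C2 epimers) | O=C1C(C)CC[C@H]2C(C)(C)CCC[C@]12C | intermediate
7 | (4aS,8aS)-2,5,5,8a-tetramethyl-3,4,4a,5,6,7,8,8a-octahydronaphthalen-1-yl trifluoromethanesulfonate | FC(F)(F)S(=O)(=O)OC1=C(C)CC[C@H]2C(C)(C)CCC[C@]12C | intermediate
8 | 4-ethoxy-4-oxobutylzinc bromide | CCOC(=O)CCC[Zn]Br | starting material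
9 | ethyl 4-[(4aS,8aS)-2,5,5,8a-tetramethyl-3,4,4a,5,6,7,8,8a-octahydronaphthalen-1-yl]butanoate | CCOC(=O)CCCC1=C(C)CC[C@H]2C(C)(C)CCC[C@]12C | intermediate
10 | 3-(trimethylsilyl)prop-2-ynal | C[Si](C)(C)C#CC=O | starting material
11 | diethyl 1-ethoxy-4-[(4aS,8aS)-2,5,5,8a-tetramethyl-3,4,4a,5,6,7,8,8a-octahydronaphthalen-1-yl]but-1-en-1-yl phosphate (alkene geometry not defined) | CCOC(OP(=O)(OCC)OCC)=CCCC1=C(C)CC[C@H]2C(C)(C)CCC[C@]12C | intermediate (not isolated)
12 | ethyl 2-(diethoxyphosphoryl)-4-[(4aS,8aS)-2,5,5,8a-tetramethyl-3,4,4a,5,6,7,8,8a-octahydronaphthalen-1-yl]butanoate (C2 epimers, formed as its lithium salt) | CCOC(=O)C(CCC1=C(C)CC[C@H]2C(C)(C)CCC[C@]12C)P(=O)(OCC)OCC | intermediate (not isolated)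
13 | ethyl (2E)-2-{2-[(4aS,8aS)-2,5,5,8a-tetramethyl-3,4,4a,5,6,7,8,8a-octahydronaphthalen-1-yl]ethyl}-5-(trimethylsilyl)pent-2-en-4-ynoate | C[Si](C)(C)C#C/C=C(/C(=O)OCC)CCC1=C(C)CC[C@H]2C(C)(C)CCC[C@]12C | intermediate
14 | (2E)-2-{2-[(4aS,8aS)-2,5,5,8a-tetramethyl-3,4,4a,5,6,7,8,8a-octahydronaphthalen-1-yl]ethyl}-5-(trimethylsilyl)pent-2-en-4-yn-1-ol | C[Si](C)(C)C#C/C=C(/CO)CCC1=C(C)CC[C@H]2C(C)(C)CCC[C@]12C | intermediate
15 | (2E)-2-{2-[(4aS,8aS)-2,5,5,8a-tetramethyl-3,4,4a,5,6,7,8,8a-octahydronaphthalen-1-yl]ethyl}pent-2-en-4-yn-1-ol | C#C/C=C(/CO)CCC1=C(C)CC[C@H]2C(C)(C)CCC[C@]12C | intermediate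
16 | but-2-ynoic acid | CC#CC(=O)O | starting material
17 | (2Z)-3-iodobut-2-enoic acid | C/C(I)=C/C(=O)O | intermediate
18 | (2Z,6E)-8-hydroxy-3-methyl-7-{2-[(4aS,8aS)-2,5,5,8a-tetramethyl-3,4,4a,5,6,7,8,8a-octahydronaphthalen-1-yl]ethyl}octa-2,6-dien-4-ynoic acid | OC(=O)/C=C(C)\C#C/C=C(/CO)CCC1=C(C)CC[C@H]2C(C)(C)CCC[C@]12C | intermediate (not isolated)
19 | (5Z)-5-{(2E)-3-(hydroxymethyl)-5-[(4aS,8aS)-2,5,5,8a-tetramethyl-3,4,4a,5,6,7,8,8a-octahydronaphthalen-1-yl]pent-2-en-1-ylidene}-4-methylfuran-2(5H)-one | CC1=CC(=O)O/C1=C\C=C(\CO)CCC1=C(C)CC[C@H]2C(C)(C)CCC[C@]12C | target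

**Step count and risks**

Total steps: 10. Longest linear sequence: 9 (steps 1 to 8, then step 10; step 9 is a one-step side branch).

Steps most likely to fail:

1. Step 2. In the first stage, deprotonation at the γ-position instead of C6, or consumption of the linchpin by Michael addition, may compete. In the second stage the tertiary radical may be reduced before it cyclises, or the salts left from the first stage may slow the iron cycle. Fallback, from 2 and 3 back to 5: the alkylation is run alone and worked up to isolate 4. HBr in AcOH at 0 °C then adds to the isopropenyl group in the Markovnikov sense and gives the tertiary bromide (5R,6S)-5-(2-bromopropan-2-yl)-2,6-dimethyl-6-[2-(phenylsulfonyl)prop-2-en-1-yl]cyclohex-2-en-1-one F1. Slow addition of Bu3SnH and AIBN in benzene at 80 °C generates the same C4 radical by bromine abstraction in a tin hydride chain and closes ring A in the 6-endo mode to give 5.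

2. Step 6. The phosphate-to-phosphonate migration may stay incomplete, and the α-branched phosphonate may add to the ynal with poor E/Z control. Fallback, from 9 back to 13: LiN(iPr)2 then CBr4 at −78 °C gives ethyl 2-bromo-4-[(4aS,8aS)-2,5,5,8a-tetramethyl-3,4,4a,5,6,7,8,8a-octahydronaphthalen-1-yl]butanoate F2. PPh3 in toluene at 90 °C gives the phosphonium bromide [1-ethoxy-1-oxo-4-[(4aS,8aS)-2,5,5,8a-tetramethyl-3,4,4a,5,6,7,8,8a-octahydronaphthalen-1-yl]butan-2-yl]triphenylphosphonium bromide F3. Aqueous NaOH gives the stabilised ylide ethyl 2-(triphenylphosphoranylidene)-4-[(4aS,8aS)-2,5,5,8a-tetramethyl-3,4,4a,5,6,7,8,8a-octahydronaphthalen-1-yl]butanoate F4. Its Wittig reaction with 10 in toluene at 80 °C, which is reliably E-selective for α-alkyl ester ylides, gives 13.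

3. Step 10. The carboxylate may close in the 6-endo-dig mode to a 2-pyranone, the alkyne may homocouple, or the ylidene geometry may drift. Fallback, from 15 and 17 back to 19: 17 is esterified (MeOH, cat. H2SO4) to methyl (2Z)-3-iodobut-2-enoate F5. Sonogashira coupling of 15 with F5 (Pd(PPh3)4, CuI, Et3N, THF) gives the isolable methyl (2Z,6E)-8-hydroxy-3-methyl-7-{2-[(4aS,8aS)-2,5,5,8a-tetramethyl-3,4,4a,5,6,7,8,8a-octahydronaphthalen-1-yl]ethyl}octa-2,6-dien-4-ynoate F6. LiOH in THF/water gives acid 18, now isolated, and AgNO3 (10 mol %) in acetone closes it by 5-exo-dig anti addition to 19.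

**Further compounds**

F1 | step 2 | (5R,6S)-5-(2-bromopropan-2-yl)-2,6-dimethyl-6-[2-(phenylsulfonyl)prop-2-en-1-yl]cyclohex-2-en-1-one | O=C1C(C)=CC[C@@H](C(C)(C)Br)[C@]1(C)CC(=C)S(=O)(=O)c1ccccc1
F2 | step 6 | ethyl 2-bromo-4-[(4aS,8aS)-2,5,5,8a-tetramethyl-3,4,4a,5,6,7,8,8a-octahydronaphthalen-1-yl]butanoate | CCOC(=O)C(Br)CCC1=C(C)CC[C@H]2C(C)(C)CCC[C@]12C
F3 | step 6 | [1-ethoxy-1-oxo-4-[(4aS,8aS)-2,5,5,8a-tetramethyl-3,4,4a,5,6,7,8,8a-octahydronaphthalen-1-yl]butan-2-yl]triphenylphosphonium bromide | CCOC(=O)C(CCC1=C(C)CC[C@H]2C(C)(C)CCC[C@]12C)[P+](c1ccccc1)(c1ccccc1)c1ccccc1.[Br-]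
F4 | step 6 | ethyl 2-(triphenylphosphoranylidene)-4-[(4aS,8aS)-2,5,5,8a-tetramethyl-3,4,4a,5,6,7,8,8a-octahydronaphthalen-1-yl]butanoate | CCOC(=O)C(CCC1=C(C)CC[C@H]2C(C)(C)CCC[C@]12C)=P(c1ccccc1)(c1ccccc1)c1ccccc1
F5 | step 10 | methyl (2Z)-3-iodobut-2-enoate | C/C(I)=C/C(=O)OC
F6 | step 10 | methyl (2Z,6E)-8-hydroxy-3-methyl-7-{2-[(4aS,8aS)-2,5,5,8a-tetramethyl-3,4,4a,5,6,7,8,8a-octahydronaphthalen-1-yl]ethyl}octa-2,6-dien-4-ynoate | COC(=O)/C=C(C)\C#C/C=C(/CO)CCC1=C(C)CC[C@H]2C(C)(C)CCC[C@]12C
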